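The route rests on cutting central ring E (rings lettered A to H from the 3,5-dihydroxyphenoxy end) at E2–E3 and E4–E5. Ring E is 1,2,3,5-tetraoxygenated: the ring D oxygen sits on E1 between the E2 and E6 hydroxyls and the ring F oxygen on E4, sites that give no handle for a convergent ether coupling. A Danheiser benzannulation exploits this pattern: heating a racemic 4-aryloxy-3-ethoxycyclobutenone that carries rings A–D with the ethynyl ether of rings F–H builds ring E in one operation, both crowded ether oxygens already attached. The permethylated partners come from iterative ether coupling and Baeyer–Villiger cycles; BBr3 finally frees all twenty hydroxyls.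

Key step: step 16

Remark: methyl ethers, plus the one ethyl ether that ethoxyacetylene brings in, are the only protecting groups, because diaryl ethers are inert to BBr3 and all nineteen alkyl groups leave in one operation; racemic and transient species are drawn without configuration at carbon.

Step 1
Reactants: 1 3,5-dimethoxyphenol; 2 2-bromo-3,4,5-trimethoxybenzaldehyde
Product: 3 2-(3,5-dimethoxyphenoxy)-3,4,5-trimethoxybenzaldehyde
Conditions: CuI (10 mol%), picolinic acid (20 mol%), K3PO4, DMSO, 90 °C, Ar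
Reagents that add atoms: none
Why: Ullmann diaryl ether coupling, in which the ortho-formyl group assists copper insertion into the C–Br bond and the unhindered phenoxide of 1 attacks, so the crowded B1–O bond forms while the formyl group marks B2 for later oxygenation.

Step 2
Reactants: 3 2-(3,5-dimethoxyphenoxy)-3,4,5-trimethoxybenzaldehyde
Product: 5 2-(3,5-dimethoxyphenoxy)-3,4,5-trimethoxyphenol, via aryl formate 4 (not isolated)
Conditions: mCPBA, CH2Cl2, 0 °C to rt; aq. NaHCO3 wash; then K2CO3 (cat.), MeOH, rt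
Reagents that add atoms: mCPBA, OOC(=O)c1cccc(Cl)c1
Why: Baeyer–Villiger oxidation, in which the electron-rich aryl group (ortho-aryloxy and para-methoxy donors) migrates in preference to hydride to give formate 4, which base-catalysed methanolysis cleaves to the B2 phenol.

Step 3
Reactants: 5 2-(3,5-dimethoxyphenoxy)-3,4,5-trimethoxyphenol; 6 4-bromo-3,5-dimethoxybenzaldehyde
Product: 7 4-[2-(3,5-dimethoxyphenoxy)-3,4,5-trimethoxyphenoxy]-3,5-dimethoxybenzaldehyde
Conditions: CuI (10 mol%), picolinic acid (20 mol%), K3PO4, DMSO, 100 °C, Ar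
Reagents that add atoms: none
Why: Ullmann diaryl ether coupling in which the para-formyl group activates the bromide of 6 between its two methoxy groups and the picolinic acid ligand is chosen for hindered partners, joining the B2 oxygen to C1.

Step 4
Reactants: 7 4-[2-(3,5-dimethoxyphenoxy)-3,4,5-trimethoxyphenoxy]-3,5-dimethoxybenzaldehyde
Product: 9 4-[2-(3,5-dimethoxyphenoxy)-3,4,5-trimethoxyphenoxy]-3,5-dimethoxyphenol, via aryl formate 8 (not isolated)
Conditions: mCPBA, CH2Cl2, 0 °C to rt; aq. NaHCO3 wash; then K2CO3 (cat.), MeOH, rt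
Reagents that add atoms: mCPBA, OOC(=O)c1cccc(Cl)c1
Why: Baeyer–Villiger oxidation with aryl migration favoured by the para-aryloxy donor, followed by methanolysis of formate 8, turns the C4 formyl group into the C4 hydroxyl.

Step 5
Reactants: 9 4-[2-(3,5-dimethoxyphenoxy)-3,4,5-trimethoxyphenoxy]-3,5-dimethoxyphenol; 2 2-bromo-3,4,5-trimethoxybenzaldehyde
Product: 10 2-{4-[2-(3,5-dimethoxyphenoxy)-3,4,5-trimethoxyphenoxy]-3,5-dimethoxyphenoxy}-3,4,5-trimethoxybenzaldehyde
Conditions: CuI (10 mol%), picolinic acid (20 mol%), K3PO4, DMSO, 90 °C, Ar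
Reagents that add atoms: none
Why: Ullmann diaryl ether coupling of the same kind as step 1, now with the unhindered C4 phenoxide, forms C4–O–D1 and leaves the formyl group on D2.

Step 6
Reactants: 10 2-{4-[2-(3,5-dimethoxyphenoxy)-3,4,5-trimethoxyphenoxy]-3,5-dimethoxyphenoxy}-3,4,5-trimethoxybenzaldehyde
Product: 12 2-{4-[2-(3,5-dimethoxyphenoxy)-3,4,5-trimethoxyphenoxy]-3,5-dimethoxyphenoxy}-3,4,5-trimethoxyphenol, via aryl formate 11 (not isolated)
Conditions: mCPBA, CH2Cl2, 0 °C to rt; aq. NaHCO3 wash; then K2CO3 (cat.), MeOH, rt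
Reagents that add atoms: mCPBA, OOC(=O)c1cccc(Cl)c1
Why: Baeyer–Villiger oxidation with migration of the electron-rich ring D and methanolysis of formate 11 give the D2 phenol, the attachment point for ring E.

Step 7
Reactants: 12 ring A–D phenol (hydroxyl on D2); 13 methyl bromoacetate
Product: 15 (ring A–D aryloxy)acetic acid, via methyl ester 14 (not isolated)
Conditions: K2CO3, DMF, rt; then LiOH, THF/H2O, rt; aq. HCl work-up
Reagents that add atoms: lithium hydroxide, [Li+].[OH-]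
Why: Williamson etherification of the D2 phenoxide with the primary α-bromo ester (SN2) followed by saponification of methyl ester 14 gives the aryloxyacetic acid without touching any aryl ether.

Step 8
Reactants: 15 (ring A–D aryloxy)acetic acid; 16 ethoxyacetylene
Product: 19 racemic 4-(ring A–D aryloxy)-3-ethoxycyclobut-2-en-1-one, via acid chloride 17 (not isolated), via aryloxyketene 18 (not isolated)
Conditions: 1-chloro-N,N,2-trimethylprop-1-en-1-amine, CH2Cl2, 0 °C to rt; then slow addition to 16 (5 equiv), Et3N, CH2Cl2, 0 °C to rt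
Reagents that add atoms: none
Why: The neutral chloroenamine converts the acid into chloride 17 without acylating the electron-rich rings, Et3N dehydrochlorinates it to aryloxyketene 18, and a ketene–ynol ether [2+2] cycloaddition in which the nucleophilic terminal carbon of ethoxyacetylene attacks the ketene carbonyl carbon gives the cyclobutenone as a racemate whose stereocentre needs no control because it becomes aromatic carbon E1.

Step 9
Reactants: 20 2,4,6-trimethoxyphenol; 21 4-fluoro-2,6-dimethoxybenzaldehyde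
Product: 22 2,6-dimethoxy-4-(2,4,6-trimethoxyphenoxy)benzaldehyde
Conditions: K2CO3, DMF, 100 °C, Ar
Reagents that add atoms: none
Why: Nucleophilic aromatic substitution by addition–elimination, in which the para-formyl group stabilises the anionic σ-adduct and fluoride leaves from an unhindered carbon, accepts the hindered phenoxide of 20 and forms H1–O–G4.

Step 10
Reactants: 22 2,6-dimethoxy-4-(2,4,6-trimethoxyphenoxy)benzaldehyde
Product: 24 2,6-dimethoxy-4-(2,4,6-trimethoxyphenoxy)phenol, via aryl formate 23 (not isolated)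
Conditions: mCPBA, CH2Cl2, 0 °C; aq. NaHCO3 wash; then K2CO3 (cat.), MeOH, rt
Reagents that add atoms: mCPBA, OOC(=O)c1cccc(Cl)c1
Why: Baeyer–Villiger oxidation, fast for a 2,6-dimethoxybenzaldehyde whose aryl group migrates readily, and methanolysis of formate 23 give the hindered G1 phenol.

Step 11
Reactants: 25 5-bromo-1,2,3-trimethoxybenzene
Product: 26 6-bromo-2,3,4-trimethoxybenzaldehyde
Conditions: Cl2CHOMe, TiCl4, CH2Cl2, 0 °C; then H2O
Reagents that add atoms: dichloromethyl methyl ether, COC(Cl)Cl; water, O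
Why: Rieche formylation, an electrophilic aromatic substitution that can only reach the two equivalent free positions of 25, each ortho and para to a methoxy group, should give a single aldehyde with bromine ortho to the formyl group.

Step 12
Reactants: 24 2,6-dimethoxy-4-(2,4,6-trimethoxyphenoxy)phenol; 26 6-bromo-2,3,4-trimethoxybenzaldehyde
Product: 27 6-[2,6-dimethoxy-4-(2,4,6-trimethoxyphenoxy)phenoxy]-2,3,4-trimethoxybenzaldehyde
Conditions: CuI (10 mol%), picolinic acid (20 mol%), K3PO4, DMSO, 90 °C, Ar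
Reagents that add atoms: none
Why: Ullmann diaryl ether coupling in which the ortho-formyl group activates a bromide with only one flanking substituent and the ligand system accepts the 2,6-dimethoxyphenoxide of 24, forming G1–O–F2.

Step 13
Reactants: 27 6-[2,6-dimethoxy-4-(2,4,6-trimethoxyphenoxy)phenoxy]-2,3,4-trimethoxybenzaldehyde
Product: 29 6-[2,6-dimethoxy-4-(2,4,6-trimethoxyphenoxy)phenoxy]-2,3,4-trimethoxyphenol, via aryl formate 28 (not isolated)
Conditions: mCPBA, CH2Cl2, 0 °C; aq. NaHCO3 wash; then K2CO3 (cat.), MeOH, rt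
Reagents that add atoms: mCPBA, OOC(=O)c1cccc(Cl)c1
Why: Baeyer–Villiger oxidation with migration of ring F, which carries ortho-methoxy, ortho-aryloxy and para-methoxy donors, and methanolysis of formate 28 unveil the F1 hydroxyl.

Step 14
Reactants: 29 ring F–H phenol (hydroxyl on F1); 30 trichloroethylene
Product: 31 (E)-1,2-dichlorovinyl ether of 29
Conditions: K2CO3, DMF, 70 °C
Reagents that add atoms: none
Why: Base eliminates HCl from trichloroethylene to dichloroacetylene, to which the F1 phenoxide adds in anti fashion, a known vinylation of phenols that gives the (E)-dichlorovinyl ether, whose geometry is of no consequence since both vinyl carbons become the alkyne.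

Step 15
Reactants: 31 (E)-1,2-dichlorovinyl ether of 29
Product: 34 ethynyl ether of 29, via chloroethynyl ether 32 (not isolated), via lithium acetylide 33 (not isolated)
Conditions: n-BuLi (2.2 equiv), THF, −78 to −40 °C; then H2O, −78 °C to rt; used at once
Reagents that add atoms: none
Why: Deprotonation and β-elimination of LiCl give chloroalkyne 32, chlorine–lithium exchange with the second equivalent of n-BuLi gives acetylide 33, and protonation at low temperature releases the terminal aryl ynol ether, a known dehydrohalogenation route to alkynyl ethers.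

Step 16
Reactants: 19 racemic 4-(ring A–D aryloxy)-3-ethoxycyclobut-2-en-1-one; 34 ethynyl ether of 29
Product: 39 3-ethoxy-2-(ring A–D aryloxy)-5-(ring F–H aryloxy)phenol (protected octamer; ring E 2-hydroxy-6-ethoxy; eighteen methyl ethers), via vinylketene 35 (not isolated), via vinylcyclobutenone 36 (not isolated), via dienylketene 37 (not isolated), via cyclohexadienone 38 (not isolated)
Conditions: 34 (1.3 equiv), degassed toluene, 80 °C then 110 °C, sealed tube, Ar
Reagents that add atoms: none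
Why: Heat opens 19 by conrotatory four-electron electrocyclic cleavage, the 4-aryloxy donor turning outward, to vinylketene 35, whose electrophilic carbonyl carbon is attacked by the nucleophilic terminal carbon of 34 in a [2+2] cycloaddition that forms E2–E3 and E4–E5 in 36. A second four-electron opening gives dienylketene 37, and ring E closes by thermal disrotatory six-electron electrocyclization between the ketene carbon (E2) and the aryloxy-bearing terminus (E1) to dienone 38, which tautomerises to phenol 39. The reaction type is the Danheiser benzannulation, established for cyclobutenones with alkoxy- and siloxyacetylenes, to whose ynol ether class 34 belongs. No stereocentre survives: those of 19, 36 and 38 are racemic and are erased when E1 becomes aromatic. The step needs regioselectivity in the cycloaddition, and the oxygen of the ynol ether secures it by polarising the triple bond, so that the ring F oxygen lands on E4, meta to the new E2 hydroxyl and para to the ring D oxygen on E1. An aryl ethynyl ether lacks the β-hydrogen needed for retro-ene loss of an alkene, so it should tolerate the temperature.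

Step 17
Reactants: 39 protected octamer phenol
Product: 40 CNP0319661.0
Conditions: BBr3 (60 equiv), CH2Cl2, −78 °C to rt, Ar; then H2O, 0 °C; isolation under Ar
Reagents that add atoms: none
Why: Lewis acid-mediated ether cleavage, in which BBr3 coordinates each alkyl aryl ether oxygen and bromide removes the methyl or ethyl group by SN2 attack, leaves the diaryl ether C–O bonds intact because they offer no sp3 carbon, so hydrolysis of the aryl borates should give the target.

Compound list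
1 | 3,5-dimethoxyphenol | COc1cc(O)cc(OC)c1 | starting material
2 | 2-bromo-3,4,5-trimethoxybenzaldehyde | COc1cc(C=O)c(Br)c(OC)c1OC | starting material
3 | 2-(3,5-dimethoxyphenoxy)-3,4,5-trimethoxybenzaldehyde (rings A–B; formyl on B2) | COc1cc(OC)cc(Oc2c(C=O)cc(OC)c(OC)c2OC)c1 | intermediate
4 | 2-(3,5-dimethoxyphenoxy)-3,4,5-trimethoxyphenyl formate | COc1cc(OC)cc(Oc2c(OC=O)cc(OC)c(OC)c2OC)c1 | intermediate
5 | 2-(3,5-dimethoxyphenoxy)-3,4,5-trimethoxyphenol (hydroxyl on B2) | COc1cc(OC)cc(Oc2c(O)cc(OC)c(OC)c2OC)c1 | intermediate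
6 | 4-bromo-3,5-dimethoxybenzaldehyde | COc1cc(C=O)cc(OC)c1Br | starting material
7 | 4-[2-(3,5-dimethoxyphenoxy)-3,4,5-trimethoxyphenoxy]-3,5-dimethoxybenzaldehyde (rings A–C; formyl on C4) | COc1cc(OC)cc(Oc2c(Oc3c(OC)cc(C=O)cc3OC)cc(OC)c(OC)c2OC)c1 | intermediate
8 | 4-[2-(3,5-dimethoxyphenoxy)-3,4,5-trimethoxyphenoxy]-3,5-dimethoxyphenyl formate | COc1cc(OC)cc(Oc2c(Oc3c(OC)cc(OC=O)cc3OC)cc(OC)c(OC)c2OC)c1 | intermediate
9 | 4-[2-(3,5-dimethoxyphenoxy)-3,4,5-trimethoxyphenoxy]-3,5-dimethoxyphenol (hydroxyl on C4) | COc1cc(OC)cc(Oc2c(Oc3c(OC)cc(O)cc3OC)cc(OC)c(OC)c2OC)c1 | intermediate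
10 | 2-{4-[2-(3,5-dimethoxyphenoxy)-3,4,5-trimethoxyphenoxy]-3,5-dimethoxyphenoxy}-3,4,5-trimethoxybenzaldehyde (rings A–D; formyl on D2) | COc1cc(OC)cc(Oc2c(Oc3c(OC)cc(Oc4c(C=O)cc(OC)c(OC)c4OC)cc3OC)cc(OC)c(OC)c2OC)c1 | intermediate
11 | 2-{4-[2-(3,5-dimethoxyphenoxy)-3,4,5-trimethoxyphenoxy]-3,5-dimethoxyphenoxy}-3,4,5-trimethoxyphenyl formate | COc1cc(OC)cc(Oc2c(Oc3c(OC)cc(Oc4c(OC=O)cc(OC)c(OC)c4OC)cc3OC)cc(OC)c(OC)c2OC)c1 | intermediate
12 | 2-{4-[2-(3,5-dimethoxyphenoxy)-3,4,5-trimethoxyphenoxy]-3,5-dimethoxyphenoxy}-3,4,5-trimethoxyphenol (ring A–D phenol; hydroxyl on D2) | COc1cc(OC)cc(Oc2c(Oc3c(OC)cc(Oc4c(O)cc(OC)c(OC)c4OC)cc3OC)cc(OC)c(OC)c2OC)c1 | intermediate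
13 | methyl bromoacetate | COC(=O)CBr | starting material
14 | methyl (ring A–D aryloxy)acetate, the aryl group of 12 bound through its D2 oxygen | COc1cc(OC)cc(Oc2c(Oc3c(OC)cc(Oc4c(OCC(=O)OC)cc(OC)c(OC)c4OC)cc3OC)cc(OC)c(OC)c2OC)c1 | intermediate
15 | (ring A–D aryloxy)acetic acid | COc1cc(OC)cc(Oc2c(Oc3c(OC)cc(Oc4c(OCC(=O)O)cc(OC)c(OC)c4OC)cc3OC)cc(OC)c(OC)c2OC)c1 | intermediate
16 | ethoxyacetylene | C#COCC | starting material
17 | (ring A–D aryloxy)acetyl chloride | COc1cc(OC)cc(Oc2c(Oc3c(OC)cc(Oc4c(OCC(Cl)=O)cc(OC)c(OC)c4OC)cc3OC)cc(OC)c(OC)c2OC)c1 | intermediate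
18 | (ring A–D aryloxy)ketene, 2-aryloxyethen-1-one | COc1cc(OC)cc(Oc2c(Oc3c(OC)cc(Oc4c(OC=C=O)cc(OC)c(OC)c4OC)cc3OC)cc(OC)c(OC)c2OC)c1 | intermediate
19 | racemic 4-(ring A–D aryloxy)-3-ethoxycyclobut-2-en-1-one | COc1cc(OC)cc(Oc2c(Oc3c(OC)cc(Oc4c(OC5C(=O)C=C5OCC)cc(OC)c(OC)c4OC)cc3OC)cc(OC)c(OC)c2OC)c1 | intermediate
20 | 2,4,6-trimethoxyphenol | COc1cc(OC)c(O)c(OC)c1 | starting material
21 | 4-fluoro-2,6-dimethoxybenzaldehyde | COc1cc(F)cc(OC)c1C=O | starting material
22 | 2,6-dimethoxy-4-(2,4,6-trimethoxyphenoxy)benzaldehyde (rings G–H; formyl on G1) | O=Cc1c(OC)cc(Oc2c(OC)cc(OC)cc2OC)cc1OC | intermediate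
23 | 2,6-dimethoxy-4-(2,4,6-trimethoxyphenoxy)phenyl formate | O=COc1c(OC)cc(Oc2c(OC)cc(OC)cc2OC)cc1OC | intermediate
24 | 2,6-dimethoxy-4-(2,4,6-trimethoxyphenoxy)phenol (hydroxyl on G1) | Oc1c(OC)cc(Oc2c(OC)cc(OC)cc2OC)cc1OC | intermediate
25 | 5-bromo-1,2,3-trimethoxybenzene | COc1cc(Br)cc(OC)c1OC | starting material
26 | 6-bromo-2,3,4-trimethoxybenzaldehyde | COc1cc(Br)c(C=O)c(OC)c1OC | intermediate
27 | 6-[2,6-dimethoxy-4-(2,4,6-trimethoxyphenoxy)phenoxy]-2,3,4-trimethoxybenzaldehyde (rings F–H; formyl on F1) | O=Cc1c(Oc2c(OC)cc(Oc3c(OC)cc(OC)cc3OC)cc2OC)cc(OC)c(OC)c1OC | intermediate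
28 | 6-[2,6-dimethoxy-4-(2,4,6-trimethoxyphenoxy)phenoxy]-2,3,4-trimethoxyphenyl formate | O=COc1c(Oc2c(OC)cc(Oc3c(OC)cc(OC)cc3OC)cc2OC)cc(OC)c(OC)c1OC | intermediate
29 | 6-[2,6-dimethoxy-4-(2,4,6-trimethoxyphenoxy)phenoxy]-2,3,4-trimethoxyphenol (ring F–H phenol; hydroxyl on F1) | Oc1c(Oc2c(OC)cc(Oc3c(OC)cc(OC)cc3OC)cc2OC)cc(OC)c(OC)c1OC | intermediate
30 | trichloroethylene | ClC=C(Cl)Cl | starting material
31 | (E)-1,2-dichlorovinyl ether of 29 | Cl/C=C(/Cl)Oc1c(Oc2c(OC)cc(Oc3c(OC)cc(OC)cc3OC)cc2OC)cc(OC)c(OC)c1OC | intermediate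
32 | chloroethynyl ether of 29 | ClC#COc1c(Oc2c(OC)cc(Oc3c(OC)cc(OC)cc3OC)cc2OC)cc(OC)c(OC)c1OC | intermediate
33 | lithium acetylide of the ethynyl ether of 29 | [Li]C#COc1c(Oc2c(OC)cc(Oc3c(OC)cc(OC)cc3OC)cc2OC)cc(OC)c(OC)c1OC | intermediate
34 | ethynyl ether of 29 (ring F–H aryl ynol ether) | C#COc1c(Oc2c(OC)cc(Oc3c(OC)cc(OC)cc3OC)cc2OC)cc(OC)c(OC)c1OC | intermediate
35 | (3Z)-4-(ring A–D aryloxy)-3-ethoxybuta-1,3-dien-1-one (vinylketene) | COc1cc(OC)cc(Oc2c(Oc3c(OC)cc(Oc4c(O/C=C(OCC)/C=C=O)cc(OC)c(OC)c4OC)cc3OC)cc(OC)c(OC)c2OC)c1 | intermediate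
36 | racemic 4-[(Z)-2-(ring A–D aryloxy)-1-ethoxyvinyl]-3-(ring F–H aryloxy)cyclobut-2-en-1-one | COc1cc(OC)cc(Oc2c(Oc3c(OC)cc(Oc4c(O/C=C(OCC)/C5C(=O)C=C5Oc6c(Oc7c(OC)cc(Oc8c(OC)cc(OC)cc8OC)cc7OC)cc(OC)c(OC)c6OC)cc(OC)c(OC)c4OC)cc3OC)cc(OC)c(OC)c2OC)c1 | intermediate
37 | (3E,5Z)-6-(ring A–D aryloxy)-5-ethoxy-3-(ring F–H aryloxy)hexa-1,3,5-trien-1-one (dienylketene) | COc1cc(OC)cc(Oc2c(Oc3c(OC)cc(Oc4c(O/C=C(OCC)/C=C(/Oc5c(Oc6c(OC)cc(Oc7c(OC)cc(OC)cc7OC)cc6OC)cc(OC)c(OC)c5OC)C=C=O)cc(OC)c(OC)c4OC)cc3OC)cc(OC)c(OC)c2OC)c1 | intermediate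
38 | racemic 6-(ring A–D aryloxy)-5-ethoxy-3-(ring F–H aryloxy)cyclohexa-2,4-dien-1-one | COc1cc(OC)cc(Oc2c(Oc3c(OC)cc(Oc4c(OC5C(=O)C=C(Oc6c(Oc7c(OC)cc(Oc8c(OC)cc(OC)cc8OC)cc7OC)cc(OC)c(OC)c6OC)C=C5OCC)cc(OC)c(OC)c4OC)cc3OC)cc(OC)c(OC)c2OC)c1 | intermediate
39 | 3-ethoxy-2-(ring A–D aryloxy)-5-(ring F–H aryloxy)phenol (protected octamer; free hydroxyl on E2, ethoxy on E6, eighteen methyl ethers) | COc1cc(OC)cc(Oc2c(Oc3c(OC)cc(Oc4c(Oc5c(O)cc(Oc6c(Oc7c(OC)cc(Oc8c(OC)cc(OC)cc8OC)cc7OC)cc(OC)c(OC)c6OC)cc5OCC)cc(OC)c(OC)c4OC)cc3OC)cc(OC)c(OC)c2OC)c1 | intermediate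
40 | CNP0319661.0, the octameric aryl ether with all twenty hydroxyls free | Oc1cc(O)cc(Oc2c(Oc3c(O)cc(Oc4c(Oc5c(O)cc(Oc6c(Oc7c(O)cc(Oc8c(O)cc(O)cc8O)cc7O)cc(O)c(O)c6O)cc5O)cc(O)c(O)c4O)cc3O)cc(O)c(O)c2O)c1 | target

Total step count: 17. Longest linear sequence: 10 steps (steps 1 to 8, then 16 and 17); the ring F–H branch (steps 9 to 15) joins at step 16.

Steps most likely to fail

Step 16. The vinylogous-ester cyclobutenone may open too slowly, the terminal ynol ether may oligomerise on heating before it captures the vinylketene, and the product phenol may be acylated by vinylketene (the last is reversed by brief K2CO3/MeOH treatment of the crude). The fallback replaces the convergent annulation by linear chain growth with the coupling and oxidation cycle of steps 3 to 6; it sets out from 12 and comes back to the route at 40. Coupling of 12 with 6 (CuI, picolinic acid, K3PO4, DMSO) would give the ring A–E aldehyde F1; mCPBA would give its formate F2 and methanolysis the ring A–E phenol F3 (hydroxyl on E4). Coupling of F3 with 2 would give the ring A–F aldehyde F4, oxidation its formate F5, and methanolysis the ring A–F phenol F6 (hydroxyl on F2). Coupling of F6 with 6 would give the ring A–G aldehyde F7, oxidation its formate F8, and methanolysis the ring A–G phenol F9 (hydroxyl on G4). Ullmann coupling of F9 with 2-iodo-1,3,5-trimethoxybenzene (COc1cc(OC)c(I)c(OC)c1) would give the icosamethyl ether F10, which BBr3 under the conditions of step 17 would convert into 40.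

Step 17. Dealkylation may stop short when partly cleaved aryl borates precipitate from CH2Cl2, and the pyrogallol-type rings B, D and F may oxidise in air while the free polyphenol is isolated. The fallback isolates through a stable derivative; it sets out from 39 and comes back at 40. After the BBr3 treatment and quench, the crude polyphenol would be acetylated at once (Ac2O, pyridine, DMAP cat.) to the icosaacetate F11. F11 can be purified on silica and resubmitted if partly alkylated material remains. Degassed methanolic HCl (AcCl in MeOH, rt) would then release 40 under acidic, non-oxidising conditions.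

Step 3. C–O bond formation at a bromide flanked by two methoxy groups with an ortho-substituted phenoxide may be slow, so that hydrodebromination of 6 and oxidative loss of the phenoxide take over. The fallback gives up copper catalysis for an uncatalysed addition–elimination, which needs no metal to insert between the two methoxy groups; it sets out from 5 and comes back at 7. Phenol 5 and 4-fluoro-3,5-dimethoxybenzaldehyde (COc1cc(C=O)cc(OC)c1F) with Cs2CO3 in DMSO at 120 °C would give 7 directly through the σ-adduct stabilised by the para-formyl group.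

Further compounds
F1 | step 16 | ring A–E aldehyde (12 extended by a 4-formyl-2,6-dimethoxyphenyl ring on the D2 oxygen) | COc1cc(OC)cc(Oc2c(Oc3c(OC)cc(Oc4c(Oc5c(OC)cc(C=O)cc5OC)cc(OC)c(OC)c4OC)cc3OC)cc(OC)c(OC)c2OC)c1
F2 | step 16 | ring A–E aryl formate | COc1cc(OC)cc(Oc2c(Oc3c(OC)cc(Oc4c(Oc5c(OC)cc(OC=O)cc5OC)cc(OC)c(OC)c4OC)cc3OC)cc(OC)c(OC)c2OC)c1
F3 | step 16 | ring A–E phenol (hydroxyl on E4) | COc1cc(OC)cc(Oc2c(Oc3c(OC)cc(Oc4c(Oc5c(OC)cc(O)cc5OC)cc(OC)c(OC)c4OC)cc3OC)cc(OC)c(OC)c2OC)c1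
F4 | step 16 | ring A–F aldehyde (formyl on F2) | COc1cc(OC)cc(Oc2c(Oc3c(OC)cc(Oc4c(Oc5c(OC)cc(Oc6c(C=O)cc(OC)c(OC)c6OC)cc5OC)cc(OC)c(OC)c4OC)cc3OC)cc(OC)c(OC)c2OC)c1
F5 | step 16 | ring A–F aryl formate | COc1cc(OC)cc(Oc2c(Oc3c(OC)cc(Oc4c(Oc5c(OC)cc(Oc6c(OC=O)cc(OC)c(OC)c6OC)cc5OC)cc(OC)c(OC)c4OC)cc3OC)cc(OC)c(OC)c2OC)c1
F6 | step 16 | ring A–F phenol (hydroxyl on F2) | COc1cc(OC)cc(Oc2c(Oc3c(OC)cc(Oc4c(Oc5c(OC)cc(Oc6c(O)cc(OC)c(OC)c6OC)cc5OC)cc(OC)c(OC)c4OC)cc3OC)cc(OC)c(OC)c2OC)c1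
F7 | step 16 | ring A–G aldehyde (formyl on G4) | COc1cc(OC)cc(Oc2c(Oc3c(OC)cc(Oc4c(Oc5c(OC)cc(Oc6c(Oc7c(OC)cc(C=O)cc7OC)cc(OC)c(OC)c6OC)cc5OC)cc(OC)c(OC)c4OC)cc3OC)cc(OC)c(OC)c2OC)c1
F8 | step 16 | ring A–G aryl formate | COc1cc(OC)cc(Oc2c(Oc3c(OC)cc(Oc4c(Oc5c(OC)cc(Oc6c(Oc7c(OC)cc(OC=O)cc7OC)cc(OC)c(OC)c6OC)cc5OC)cc(OC)c(OC)c4OC)cc3OC)cc(OC)c(OC)c2OC)c1
F9 | step 16 | ring A–G phenol (hydroxyl on G4) | COc1cc(OC)cc(Oc2c(Oc3c(OC)cc(Oc4c(Oc5c(OC)cc(Oc6c(Oc7c(OC)cc(O)cc7OC)cc(OC)c(OC)c6OC)cc5OC)cc(OC)c(OC)c4OC)cc3OC)cc(OC)c(OC)c2OC)c1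
F10 | step 16 | icosamethyl ether of 40 | COc1cc(OC)cc(Oc2c(Oc3c(OC)cc(Oc4c(Oc5c(OC)cc(Oc6c(Oc7c(OC)cc(Oc8c(OC)cc(OC)cc8OC)cc7OC)cc(OC)c(OC)c6OC)cc5OC)cc(OC)c(OC)c4OC)cc3OC)cc(OC)c(OC)c2OC)c1
F11 | step 17 | icosaacetate of 40 | CC(=O)Oc1cc(OC(C)=O)cc(Oc2c(Oc3c(OC(C)=O)cc(Oc4c(Oc5c(OC(C)=O)cc(Oc6c(Oc7c(OC(C)=O)cc(Oc8c(OC(C)=O)cc(OC(C)=O)cc8OC(C)=O)cc7OC(C)=O)cc(OC(C)=O)c(OC(C)=O)c6OC(C)=O)cc5OC(C)=O)cc(OC(C)=O)c(OC(C)=O)c4OC(C)=O)cc3OC(C)=O)cc(OC(C)=O)c(OC(C)=O)c2OC(C)=O)c1
F0 | step 3 | none | none
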